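The constants stand for no real mixture.

You come from the earlier reading of this flask at 8.0 s with the hunch that more gas per second is what pays, and you want a number for 20 s.

    dissolved gas + target → over-reaction product (k1 = 10.2 M⁻¹ s⁻¹)
    target ⇌ isomer of the product (K2 = 0.92, k2 = 0.0149 s⁻¹)
    gas phase ⇌ dissolved gas, rate k3*(csat - [dissolved gas]) (k3 = 0.749 s⁻¹, csat = 14 mM)
    substrate + dissolved gas → target (k4 = 67.8 M⁻¹ s⁻¹)
    crystals ⇌ target, rate k5*(cs5 - [target]) while solid is left; crystals form when [target] > cs5 (cs5 = 0.052 M, k5 = 1.53 s⁻¹)

substrate 0.25 M; gas phase 14 mM (held); time 20 s

- amounts and yields of target count crystals too
- given per volume of solution although it is solid: crystals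
- at the start none of the gas is dissolved
- run time (flask): 20 s

1. how much target and crystals together there is at 20 s, in percent of the substrate charged
2. the change that raises the amount of target and crystals together at 20 s, in percent of the substrate charged most ("none" if none brings more than 2 percentage points) (maple / birch / larch / oak / none)
3. amount of target and crystals together at 20 s, in percent of the substrate charged, after oak

- maple: doubling the saturation concentration of gas phase, all else as stated
- birch: doubling the dissolution coefficient of step 5, all else as stated
- larch: doubling the solubility in step 5, all else as stated
- oak: doubling the transfer coefficient of step 3, all else as stated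

I freeze [dissolved gas]. The reaction with substrate alone removes it with a half-life of 0.041 s at the charged substrate, far shorter than the run, so I give it a small steady value and let transfer run at its coefficient times the saturation concentration. That product is the gas feed, the most gas per second an empty solution takes up: 10.5 mM s⁻¹. Over the run it offers 83.9 % of the charge, less than the charge, and at the charged substrate dissolved gas reacts away faster than transfer relaxes, so in this flask I treat transfer as the rate-limiting step.

The feed brings [target] to the solubility after 4.96 s, well inside the run, so I hold it there. With substrate at half the charge, the steady gas costs 8.84 % of the feed in driving force. The selectivity factor towards over-reaction is 6.26 %, counted twice because each event spends a gas and a target. Isomer, reckoned by the forward step of its equilibrium, takes 5.43 %. That leaves 60.5 %.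

Oak and maple both double the feed, which by my estimate has offered the whole charge after 11.9 s. For the remaining time, I set gas at the doubled feed over that flask's transfer coefficient plus the over-reaction's first-order constant. My estimate of over-reaction is then 17.7 % under oak, less than 28.1 % under maple. By this estimate oak keeps 76.8 %, and my choice is oak.

The forecast, saying “Gas transfer is the bottleneck”, gives 62 %, above me, the same oak, and 72 %, below me.

The simulation gives 64.2 %, oak with a gain of 13 percentage points, and 76.8 %.

In this flask at 20.0 s, the feed has offered 83.9 % and substrate has fallen by 73.3 %, with [dissolved gas] reading 0.00176 M, below the saturation concentration. The same flask read at 8.0 s has been offered 33.6 % by the feed. There substrate has fallen by 30.8 %, [dissolved gas] reads 8.00 × 10⁻⁴ M, and target and crystals together stand at 28.4 %, of which 5.51 % is crystals.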